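Litres per mole is the unit we want here: at one temperature a plateau in percent shifts with the charges, while a quotient in that unit can be carried from one charge to another.

the same everywhere: reagent 0.0225 M; catalyst 25 µM; temperature 25 °C

| run | starting material | remark | time |
|---|---|---|---|
| oak | 0.025 M | the very flask that is asked about, followed so far |  |
| birch | 0.017 M | run made earlier |  |
| flask | 0.025 M |  | 4.0 d |

| run | time / h | target / % | starting material / % |
|---|---|---|---|
| oak | 8.00 | 35 | 44 |
| oak | 15.0 | 48 | 35 |
| oak | 25.0 | 49 | 31 |
| oak | 30.0 | 49 | 32 |
| oak | 40.0 | 52 | 32 |
| oak | 50.0 | 54 | 28 |
| oak | 60.0 | 52 | 30 |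
| birch | 0.500 | 4 | 93 |
| birch | 0.833 | 11 | 86 |
| birch | 1.33 | 14 | 77 |
| birch | 2.00 | 20 | 73 |
| birch | 3.00 | 21 | 63 |
| birch | 5.00 | 32 | 51 |
| birch | 8.00 | 42 | 38 |

(standard deviation of a reading: 2 percentage points)

- green: at 4.0 d add catalyst, 100% of the amount charged, then wait 50 h
- red: change nothing and wait 50 h more
- amber: at 4.0 d raise the temperature by 10 K, then wait 50 h
- violet: at 4.0 d add reagent, 50.0% of the amount charged, then wait 50 h
- blue: at 4.0 d take out 90% of the target then present, then wait 50 h

- what is taken out of target is counted as made
- candidate steps: starting material + reagent <-> target; starting material + reagent <-> isomer of the product; target + catalyst <-> isomer of the product + catalyst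
- the earlier runs do not show what temperature does; that part of a forecast is a guess
- additions bring no volume worth counting

- target, in percent of the starting material first charged, at 4.0 d
- which option adds most target ("none" when 2 percentage points or less is all one gets) (green / red / amber / violet / blue / none)
- target present, with what was taken out counted in, in percent of the starting material first charged, after violet
- target present, with what was taken out counted in, in percent of the starting material first charged, after blue

Has the oak run, which is the asked flask followed so far, stopped? From 40.0 h to 60.0 h target reads 52%, 54%, 52% and starting material 32%, 28%, 30%. That is a level within the scatter of 2 percentage points, so for 4.0 d we commit to its means, 52.7% target and 30.0% starting material.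

What does this level say? In this flask reagent is the limiting reagent. As read from these means, 17.5 mM of each charge has reacted in oak, leaving [starting material] = 7.50 mM and [reagent] = 5.00 mM. We name the plateau quotient: [target] plus [isomer of the product], divided by [starting material] times [reagent]. From oak it reads 467 L mol⁻¹, and target is 75.2% of what reacted. Free reagent comes by subtraction, so the starting material reading on the plateau is the one to watch.

What do the options do to it? Oak reached its level in about 25.0 h, and 50 h is twice that, so we let each option reach the same quotient and share. Red and green leave the totals as they are, and amber is a guess. Violet raises the reagent total to 33.8 mM, and solving the quotient gives 21.3 mM reacted, so 64.2% target. Blue removes target amounting to 47.4% of the starting material charged, leaving totals of 13.1 mM of starting material and 10.6 mM of reagent, with what is held in the remaining target and isomer of the product counted in. These give 7.66 mM reacted, so 70.5% counted in all. We choose blue.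

The forecast, holding “so this is equilibrium rather than a stall”, also chooses blue, with 54% now, more than our level, 64% after violet, and 68% after blue, less than our figure.

The flask gives 52.6%, best blue, 63.7% after violet and 70.2% after blue.

    starting material + reagent ⇌ target (K = 410 L mol⁻¹, k = 0.00150 L mol⁻¹ s⁻¹, Ea = 52.0 kJ mol⁻¹, ΔH = 14.0 kJ mol⁻¹)
    starting material + reagent ⇌ isomer of the product (K = 150 L mol⁻¹, k = 8.50 × 10⁻⁴ L mol⁻¹ s⁻¹, Ea = 77.0 kJ mol⁻¹, ΔH = −12.0 kJ mol⁻¹)
    target + catalyst ⇌ isomer of the product + catalyst, rate k3*[catalyst]*[target] forward; the back reaction follows from the equilibrium constant (k = 0.200 L mol⁻¹ s⁻¹, Ea = 50.0 kJ mol⁻¹)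
    (constants at 25 °C)

The slowest mode of the flask as it stands at 96.0 h has a half-life of 8.34 h, shorter than the 50 h of waiting. Now the quotient goes to a neighbour flask charged with 0.015 M of starting material. It gives 12.4 mM reacted, so 62.2% target, and that neighbour holds 61.9%.

(Readings and results were computed with constants of no real substance; scatter was added.)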